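Remark: every atom keeps the germacrane number of the target in all intermediates (ring C1–C10, lactone carbons C11–C13, C14 on C10, C15 on C4), also in the carvone-derived ring compounds.

## The problem

Compound 29 is a germacran-6,12-olide: a cyclodecane ring (C1–C10) with a (Z)-trisubstituted C4=C5 olefin, a trans-fused α-methylene-γ-butyrolactone across C6–C7, an angelate on C9 and five stereocenters (3S, 6R, 7S, 9S, 10S). The ten-membered ring is the central difficulty: it is strained, every closure competes with oligomerization, and its cis olefin is flanked by two allylic C–O bonds (C3 and C6) on opposite faces, so that no peroxide or ether bridge can deliver both. The stereocenters fall into two groups. C6, C7 and C9 are 1,2- and 1,3-related and can control one another on a six-membered ring, and C10, a tertiary carbinol next to C9, can be set from C9 by chelation, but reliably only in an open chain. C3 is remote from all the others and needs reagent control. The methylene lactone (Michael acceptor), the angelate (Z to E isomerization, acyl transfer) and the allylic carbinols at C3 and C6 forbid strong nucleophiles, hydrides, bases and acids late in the route.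

Two features of the structure are used. First, C5, C6, C7, C8, C9 and C10 with C14 and the three-carbon unit C11–C13 are, atom for atom, the ring, the methyl group and the isopropenyl group of carvone, and the C5–C10 bond is the C(=O)–C(CH3) bond of the terpene. Second, the remaining four-carbon bridge C1–C4 ends in a carbinol (C3) bonded directly to an olefinic carbon (C4). The ring bond C3–C4 can therefore be made by adding a C4 alkenyl metal, whose iodide precursor carries iodine cis to C6, to a C3 aldehyde. The six-membered ring thus serves as a template for three stereocenters, is cut between C5 and C10, and is closed again four carbons larger.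

## Retrosynthesis

**Lactone last (29 to 26).** The C12–O6 bond and the C12 oxidation level are removed first, which leads to tetraol 26 with a primary allylic alcohol at C12. Unlike a cut of the lactone at C6–C7, this keeps C6 and C7 in the precursor as existing stereocenters and keeps the Michael acceptor out of every organometallic step. The forward reaction must oxidize a primary allylic alcohol beside two secondary ones.

**C3 by reagent control (26 to 25, 24, 23).** Desilylation links 26 to 25. The C3–H bond of 25 is cut to give enone 24, which is the common oxidation product of both C3 epimers of cyclodecenol 23. This takes the one isolated stereocenter out of the ring closure and hands it to a chiral reducing catalyst. The price is two steps, and the ring closure no longer has to be selective.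

**The ring bond C3–C4 (23 to 22).** This is the key cut. Its neighbours are worse: C4=C5 would have to form as a strained trisubstituted olefin between two oxygenated carbons, C6–C7 would create two stereocenters in the macrocyclization, and C10–C1 would need an alkyl nucleophile to close a ten-membered ring. The precursor 22 is an open chain with an aldehyde at C3 and a (Z)-iodoalkene at C4; all other stereocenters are already in place. The forward reaction must keep the olefin geometry and close a ten-membered ring.

**Chain ends (22 to 19, 17, 16, 14).** The C3 aldehyde comes from the terminal olefin of an allyl group (C1–C3), the C9 ester from angelic acid 18, and the iodoalkene from a C5 aldehyde 14 and the two-carbon ylide derived from phosphonium salt 15 (C4 and C15). Each cut removes one functional group and uses a standard reaction.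

**C10–C1 and the C10 stereocenter (14 to 12 to 10).** The allyl group (reagent 11) is cut from C10, which leaves the α-alkoxy methyl ketone 10. In the open chain the C9 ether oxygen and the ketone form a five-membered chelate, so C9 sets C10. The same addition on a ring ketone would have no such guarantee.

**The template bond C5–C10 (10 to 9).** Keto ester 10 has a methyl ketone at C10 and an ester at C5, the two products of an oxidative α-ketol cleavage. Joining C5 and C10 again gives the cyclohexanone α-ketol 9. This is the largest simplification: three stereocenters of an open chain become substituents on a six-membered ring.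

**Ring-controlled oxygenation (9 to 1).** The C9 ether and the C10 hydroxyl of 9 come from trans opening of epoxide 8, the epoxide from the enone of 7, and the C6 oxygen from α′-hydroxylation of the enone 4. Both oxygens are directed by the C7 side chain. The C12 oxygen comes from allylic chlorination of the isopropenyl group of (R)-carvone 1. All of this is substrate control from the one purchased stereocenter C7.

## Roads not taken

Alternative 1: the most obvious cut is the C6–C7 ring bond together with the lactone C–O bond. The forward key step would be an intramolecular Barbier-type allylation (CrCl2, Nozaki–Hiyama–Kishi conditions) of the (Z)-enal A1 by its own 2-(bromomethyl)acrylate end, closing ring and lactone at once to the silyl ether A2 of 29. The chosen plan is better for three reasons. A1 contains a (Z)-γ-oxygenated enal, which isomerizes readily to the E isomer and would then give the wrong ring olefin. C6 and C7 would both be created in the macrocyclization, with their absolute sense controlled only by the distant centers C3, C9 and C10. And A1 still needs a separate asymmetric assembly of C3, C9 and C10, so no steps are saved.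

Alternative 2: cut C2–C3 and reconnect C5–C10, an anionic oxy-Cope ring expansion of the cis-1-vinyl-2-isopropenylcyclohexanol A3 to the (Z)-cyclodec-5-enone A4. It makes ring and olefin in one step from a six-membered ring. It was rejected for four reasons. C10 must be the carbinol carbon of A3, so the template cannot carry C14 and is no longer a cheap terpene. The methyl group must then be added to the ring ketone A4, where the chelate model of step 8 predicts the C10 epimer, because methyl and the C1 chain have exchanged the roles of nucleophile and resident group. The C3 oxygen is missing, and allylic oxidation of the cis olefin would favour C15. Finally, the Z geometry requires the vinyl group to be delivered axially, cis to the isopropenyl group.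

Alternative 3: cut C6–C7 as a [2,3]-Wittig ring contraction of the thirteen-membered bis-allylic ether A5 to the cyclodecenol A6, which would form the ring bond, the C6 carbinol and the exocyclic methylene at once. The chosen plan is better because the configuration of C6 and C7 relative to C3, C9 and C10 would rest on the conformation of a flexible macrocycle, the deprotonation would have to distinguish C6 from the second allylic ether carbon C13, and the macrocyclic ether needs its own ring closure, so two macrocyclic events replace one.

Key step: step 16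

## Route

Step 1
Reactants: 1 (R)-carvone
Product: 2 10-chlorocarvone (C12 allylic chloride)
Conditions: Ca(OCl)2, CO2 (solid), CH2Cl2/H2O, 0 °C
Reagents that add atoms: calcium hypochlorite, [Ca+2].[O-]Cl.[O-]Cl
Why: Ene-type allylic chlorination by hypochlorous acid made in the flask; the electron-rich 1,1-disubstituted isopropenyl olefin reacts, the electron-poor enone does not, and C7 is untouched.

Step 2
Reactants: 2 10-chlorocarvone
Product: 4 10-hydroxycarvone (C12 primary allylic alcohol), via acetate 3 (not isolated)
Conditions: KOAc, 18-crown-6 (cat.), MeCN, 60 °C; then K2CO3 (cat.), MeOH, rt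
Reagents that add atoms: potassium acetate, CC(=O)[O-].[K+]
Why: SN2 displacement of the primary allylic chloride by acetate (SN2 and SN2′ give the same product in this symmetrical allyl unit), then transesterification of 3 with methanol under conditions mild enough for the enone.

Step 3
Reactants: 4 10-hydroxycarvone
Product: 6 enone diol (C6 hydroxyl trans to the C7 side chain), via dipotassium enolate 5 (not isolated)
Conditions: KN(SiMe3)2 (2.2 equiv), THF, −78 °C; then 2-(phenylsulfonyl)-3-phenyloxaziridine, −78 °C
Reagents that add atoms: 2-(phenylsulfonyl)-3-phenyloxaziridine, O=S(=O)(N1OC1c1ccccc1)c1ccccc1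
Why: Kinetic deprotonation at the α′ carbon C6 gives the cross-conjugated enolate (the C12 alkoxide forms first), and enolate hydroxylation by the N-sulfonyloxaziridine occurs on the face anti to the C7 side chain; the resulting trans C6/C7 arrangement is also the thermodynamically preferred one at this epimerizable center.

Step 4
Reactants: 6 enone diol
Product: 7 bis(tert-butyldimethylsilyl) ether of 6
Conditions: TBSCl, imidazole, DMF, rt
Reagents that add atoms: tert-butyldimethylsilyl chloride, CC(C)(C)[Si](C)(C)Cl
Why: Standard silylation of the primary and the secondary alcohol; both ethers are meant to survive bases, organometallic reagents, chromium salts and oxidants up to step 19.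

Step 5
Reactants: 7 bis-silyl ether
Product: 8 epoxy ketone (9,10-epoxide, oxygen anti to the C7 side chain)
Conditions: 30% H2O2, NaOH (cat.), MeOH, −10 °C
Reagents that add atoms: hydrogen peroxide, OO
Why: Nucleophilic (Weitz–Scheffer) epoxidation: hydroperoxide adds axially to C9 of the enone anti to the equatorial C7 side chain, as with carvone itself, so both epoxide C–O bonds lie on the face opposite to C11; the isolated olefin is inert to this oxidant.

Step 6
Reactants: 8 epoxy ketone
Product: 9 α-ketol (C9 2-naphthylmethyl ether syn to the C7 side chain, C10 tertiary alcohol, C5 ketone)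
Conditions: 2-naphthalenemethanol, BF3·OEt2 (cat.), CH2Cl2, −30 °C
Reagents that add atoms: 2-naphthalenemethanol, OCc1ccc2ccccc2c1
Why: Lewis-acid-catalysed alcoholysis of the α,β-epoxy ketone: attack occurs at C9, remote from the carbonyl (positive charge at C10 is disfavoured next to C=O), with inversion (trans-diaxial opening), which puts the C9 oxygen on the face of C11 as in the target.

Step 7
Reactants: 9 α-ketol
Product: 10 open-chain keto ester (C5 methyl ester, C10 methyl ketone)
Conditions: Pb(OAc)4, MeOH/benzene, 0 °C
Reagents that add atoms: methanol, CO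
Why: Oxidative cleavage of the α-ketol by lead tetraacetate through its methyl hemiketal cuts the C5–C10 ring bond, turning C5 into the ester and C10 into the methyl ketone; C6, C7 and C9 are untouched and the two chain ends are differentiated.

Step 8
Reactants: 10 keto ester; 11 allylmagnesium bromide
Product: 12 tertiary alcohol (9S,10S; allyl group = C1–C3)
Conditions: MgBr2·OEt2, CH2Cl2, −78 °C; then 11 (Et2O), −78 °C
Reagents that add atoms: none
Why: Chelation-controlled Grignard addition (Cram chelate model): magnesium bridges the C10 carbonyl and the C9 arylmethyl ether oxygen, and the allyl group attacks the chelate face that carries H-9, not C8, which gives the 10S carbinol; the ketone reacts much faster than the α-silyloxy ester at −78 °C.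

Step 9
Reactants: 12 tertiary alcohol
Product: 13 C10 triethylsilyl ether
Conditions: TESOTf, 2,6-lutidine, CH2Cl2, −78 to 0 °C
Reagents that add atoms: triethylsilyl trifluoromethanesulfonate, CC[Si](CC)(CC)OS(=O)(=O)C(F)(F)F
Why: Silylation of the tertiary alcohol with the silyl triflate; it prevents lactol formation with the C3 aldehyde of step 15 and keeps a free alkoxide out of steps 11 and 16.

Step 10
Reactants: 13 silyl ether ester
Product: 14 C5 aldehyde
Conditions: i-Bu2AlH, CH2Cl2, −78 °C
Reagents that add atoms: none
Why: Partial reduction of the α-silyloxy methyl ester: the aluminium hemiacetal is stable at −78 °C and releases the aldehyde on work-up; C6 does not epimerize under these non-basic conditions.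

Step 11
Reactants: 14 C5 aldehyde; 15 ethyltriphenylphosphonium iodide
Product: 16 (Z)-iodoalkene (C4=C5, iodine on C4 cis to C6, C15 trans)
Conditions: 15, n-BuLi, THF, rt; I2, −78 °C; NaN(SiMe3)2, −78 °C; then 14, −78 to −20 °C
Reagents that add atoms: iodine, II
Why: Stork–Zhao-type Wittig olefination with the α-iodo ylide; the kinetic selectivity of the non-stabilized ylide gives the (Z)-2-iodoalkene, which fixes the geometry of the later ring olefin.

Step 12
Reactants: 16 iodoalkene
Product: 17 C9 alcohol
Conditions: DDQ, CH2Cl2/pH 7 buffer, 0 °C to rt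
Reagents that add atoms: none
Why: Oxidative cleavage of the electron-rich 2-naphthylmethyl ether by DDQ (hydride abstraction, hydrolysis of the oxocarbenium ion); silyl ethers, iodoalkene and isolated olefins are inert.

Step 13
Reactants: 17 C9 alcohol; 18 angelic acid
Product: 19 C9 angelate
Conditions: 18, 2,4,6-trichlorobenzoyl chloride, Et3N, toluene, rt; then 17, 75 °C
Reagents that add atoms: none
Why: Yamaguchi esterification through the mixed anhydride without a nucleophilic catalyst, the conditions under which angelic acid is transferred without Z to E isomerization; C9–OH is the only free hydroxyl group.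

Step 14
Reactants: 19 angelate
Product: 21 C3 primary alcohol, via alkylborane 20 (not isolated)
Conditions: 9-BBN, THF, 0 °C to rt; then 30% H2O2, aq. NaOAc, 0 °C
Reagents that add atoms: hydrogen peroxide, OO
Why: Hydroboration–oxidation: the bulky dialkylborane adds anti-Markovnikov to the monosubstituted terminal olefin much faster than to the 1,1-disubstituted C11=C13 olefin, the iodoalkene or the enoate, and buffered peroxide oxidizes the C–B bond with the angelate intact.

Step 15
Reactants: 21 primary alcohol
Product: 22 iodo aldehyde (C3 aldehyde)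
Conditions: Dess–Martin periodinane, CH2Cl2, rt
Reagents that add atoms: none
Why: Dess–Martin oxidation under neutral conditions; no epimerizable center is α to the new aldehyde and the silylated C10 oxygen cannot form a lactol.

Step 16
Reactants: 22 iodo aldehyde
Product: 23 (4Z)-cyclodecenol (both C3 epimers)
Conditions: CrCl2 (excess), NiCl2 (cat.), DMSO/THF, rt, slow addition at high dilution
Reagents that add atoms: none
Why: Nozaki–Hiyama–Kishi macrocyclization: zerovalent nickel (formed from NiCl2 by divalent chromium) inserts into the C4–I bond with retention, the alkenyl group passes to trivalent chromium, and the alkenylchromium species adds to the C3 aldehyde, the strong Cr–O bond making the closure irreversible. The closest known reaction type is the nickel/chromium-mediated closure of medium rings from alkenyl iodide aldehydes. The ten-membered carbocycle closes in a 10-exo-trig mode by attack of C4 on C3. The only new stereocenter, C3, is governed by the macrocyclic transition state and is not relied on: both epimers converge on enone 24 in step 17 and C3 is then set by the catalyst of step 18. The step needs retention of the Z olefin, which is secured because alkenylchromium reagents do not invert and iodine was placed cis to C6 in step 11. It needs ring closure over oligomerization, which is favoured by slow addition at high dilution, by the fully substituted C10 (gem-disubstituent effect) and by the cis olefin, which turns the two chain ends toward each other. It needs chemoselectivity, which rests on the inertness of alkenylchromium reagents toward esters, silyl ethers and isolated olefins. The precursor is an open chain whose other four stereocenters are already fixed, so the step adds only the ring.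

Step 17
Reactants: 23 cyclodecenol
Product: 24 (4Z)-cyclodecenone (C3 ketone)
Conditions: Dess–Martin periodinane, CH2Cl2, 0 °C
Reagents that add atoms: none
Why: Dess–Martin oxidation of the allylic alcohol; both C3 epimers give the same enone, so the stereochemical outcome of step 16 is immaterial.

Step 18
Reactants: 24 cyclodecenone
Product: 25 (3S)-cyclodecenol
Conditions: (R)-2-methyl-CBS-oxazaborolidine, catecholborane, toluene, −78 °C
Reagents that add atoms: none
Why: Corey–Bakshi–Shibata reduction: the ketone binds to the (R)-oxazaborolidine with the alkenyl carbon C4 as the large and the C2 methylene as the small group, and hydride is delivered to the face that gives the 3S allylic alcohol; 1,2-reduction is favoured and the enoate ester is untouched at −78 °C.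

Step 19
Reactants: 25 (3S)-cyclodecenol
Product: 26 tetraol (free hydroxyl at C3, C6, C10 and C12; C9 angelate)
Conditions: HF·pyridine, pyridine/THF, 0 °C to rt
Reagents that add atoms: none
Why: Fluoride-mediated cleavage of all three silyl ethers in one operation under buffered, weakly acidic conditions that leave the angelate and the allylic alcohols intact.

Step 20
Reactants: 26 tetraol
Product: 29 target (CNP0549192.1), via hydroxy aldehyde 27 (not isolated), via lactol 28 (not isolated)
Conditions: TEMPO (cat.), PhI(OAc)2, CH2Cl2, rt
Reagents that add atoms: none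
Why: The oxoammonium oxidation selects the primary allylic alcohol; aldehyde 27 is trapped by the C6 hydroxyl as the five-membered lactol 28 (5-exo-trig), which is oxidized to the lactone; C6 and C7 are trans on the ring since step 3, so the lactone is trans-fused.

## Compound list

1 | (R)-carvone | CC1=CC[C@@H](C(C)=C)CC1=O | starting material
2 | 10-chlorocarvone, (R)-5-(3-chloroprop-1-en-2-yl)-2-methylcyclohex-2-en-1-one | CC1=CC[C@@H](C(=C)CCl)CC1=O | intermediate
3 | 10-acetoxycarvone | CC1=CC[C@@H](C(=C)COC(C)=O)CC1=O | intermediate
4 | 10-hydroxycarvone | CC1=CC[C@@H](C(=C)CO)CC1=O | intermediate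
5 | dipotassium salt of 4 (C12 alkoxide, C5–C6 enolate) | CC1=CC[C@@H](C(=C)CO[K])C=C1O[K] | intermediate
6 | enone diol, C6 hydroxyl trans to the C7 side chain | CC1=CC[C@@H](C(=C)CO)[C@H](O)C1=O | intermediate
7 | bis(tert-butyldimethylsilyl) ether of 6 | CC1=CC[C@@H](C(=C)CO[Si](C)(C)C(C)(C)C)[C@H](O[Si](C)(C)C(C)(C)C)C1=O | intermediate
8 | epoxy ketone, 9,10-epoxide anti to the C7 side chain | C[C@@]12O[C@@H]1C[C@@H](C(=C)CO[Si](C)(C)C(C)(C)C)[C@H](O[Si](C)(C)C(C)(C)C)C2=O | intermediate
9 | α-ketol, C9 2-naphthylmethyl ether syn to the C7 side chain, C10 tertiary alcohol | C[C@@]1(O)[C@@H](OCc2ccc3ccccc3c2)C[C@@H](C(=C)CO[Si](C)(C)C(C)(C)C)[C@H](O[Si](C)(C)C(C)(C)C)C1=O | intermediate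
10 | open-chain keto ester (C5 methyl ester, C10 methyl ketone) | CC(=O)[C@@H](OCc1ccc2ccccc2c1)C[C@@H](C(=C)CO[Si](C)(C)C(C)(C)C)[C@H](O[Si](C)(C)C(C)(C)C)C(=O)OC | intermediate
11 | allylmagnesium bromide | C=CC[Mg]Br | starting material
12 | (9S,10S) tertiary alcohol with allyl group on C10 | C=CC[C@](C)(O)[C@@H](OCc1ccc2ccccc2c1)C[C@@H](C(=C)CO[Si](C)(C)C(C)(C)C)[C@H](O[Si](C)(C)C(C)(C)C)C(=O)OC | intermediate
13 | C10 triethylsilyl ether of 12 | C=CC[C@](C)(O[Si](CC)(CC)CC)[C@@H](OCc1ccc2ccccc2c1)C[C@@H](C(=C)CO[Si](C)(C)C(C)(C)C)[C@H](O[Si](C)(C)C(C)(C)C)C(=O)OC | intermediate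
14 | C5 aldehyde | C=CC[C@](C)(O[Si](CC)(CC)CC)[C@@H](OCc1ccc2ccccc2c1)C[C@@H](C(=C)CO[Si](C)(C)C(C)(C)C)[C@H](O[Si](C)(C)C(C)(C)C)C=O | intermediate
15 | ethyltriphenylphosphonium iodide | CC[P+](c1ccccc1)(c1ccccc1)c1ccccc1.[I-] | starting material
16 | (Z)-iodoalkene, iodine on C4 cis to C6 | C=CC[C@](C)(O[Si](CC)(CC)CC)[C@@H](OCc1ccc2ccccc2c1)C[C@@H](C(=C)CO[Si](C)(C)C(C)(C)C)[C@H](O[Si](C)(C)C(C)(C)C)/C=C(\I)C | intermediate
17 | C9 alcohol | C=CC[C@](C)(O[Si](CC)(CC)CC)[C@@H](O)C[C@@H](C(=C)CO[Si](C)(C)C(C)(C)C)[C@H](O[Si](C)(C)C(C)(C)C)/C=C(\I)C | intermediate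
18 | angelic acid, (Z)-2-methylbut-2-enoic acid | C/C=C(/C)C(=O)O | starting material
19 | C9 angelate | C=CC[C@](C)(O[Si](CC)(CC)CC)[C@@H](OC(=O)/C(C)=C\C)C[C@@H](C(=C)CO[Si](C)(C)C(C)(C)C)[C@H](O[Si](C)(C)C(C)(C)C)/C=C(\I)C | intermediate
20 | B-alkyl-9-borabicyclo[3.3.1]nonane, boron on C3 | C(CC[C@](C)(O[Si](CC)(CC)CC)[C@@H](OC(=O)/C(C)=C\C)C[C@@H](C(=C)CO[Si](C)(C)C(C)(C)C)[C@H](O[Si](C)(C)C(C)(C)C)/C=C(\I)C)B1C2CCCC1CCC2 | intermediate
21 | C3 primary alcohol | OCCC[C@](C)(O[Si](CC)(CC)CC)[C@@H](OC(=O)/C(C)=C\C)C[C@@H](C(=C)CO[Si](C)(C)C(C)(C)C)[C@H](O[Si](C)(C)C(C)(C)C)/C=C(\I)C | intermediate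
22 | iodo aldehyde (C3 aldehyde) | O=CCC[C@](C)(O[Si](CC)(CC)CC)[C@@H](OC(=O)/C(C)=C\C)C[C@@H](C(=C)CO[Si](C)(C)C(C)(C)C)[C@H](O[Si](C)(C)C(C)(C)C)/C=C(\I)C | intermediate
23 | (4Z)-cyclodecenol, both C3 epimers | OC1CC[C@](C)(O[Si](CC)(CC)CC)[C@@H](OC(=O)/C(C)=C\C)C[C@@H](C(=C)CO[Si](C)(C)C(C)(C)C)[C@H](O[Si](C)(C)C(C)(C)C)/C=C1/C | intermediate
24 | (4Z)-cyclodecenone, C3 ketone | O=C1CC[C@](C)(O[Si](CC)(CC)CC)[C@@H](OC(=O)/C(C)=C\C)C[C@@H](C(=C)CO[Si](C)(C)C(C)(C)C)[C@H](O[Si](C)(C)C(C)(C)C)/C=C1/C | intermediate
25 | (3S)-cyclodecenol | O[C@H]1CC[C@](C)(O[Si](CC)(CC)CC)[C@@H](OC(=O)/C(C)=C\C)C[C@@H](C(=C)CO[Si](C)(C)C(C)(C)C)[C@H](O[Si](C)(C)C(C)(C)C)/C=C1/C | intermediate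
26 | tetraol, C9 angelate | O[C@H]1CC[C@](C)(O)[C@@H](OC(=O)/C(C)=C\C)C[C@@H](C(=C)CO)[C@H](O)/C=C1/C | intermediate
27 | C12 aldehyde of 26 | O[C@H]1CC[C@](C)(O)[C@@H](OC(=O)/C(C)=C\C)C[C@@H](C(=C)C=O)[C@H](O)/C=C1/C | intermediate
28 | lactol (C12 hemiacetal with O6) | C=C1C(O)O[C@@H]2/C=C(/C)[C@@H](O)CC[C@](C)(O)[C@@H](OC(=O)/C(C)=C\C)C[C@@H]12 | intermediate
29 | CNP0549192.1, (3S,6R,7S,9S,10S,4Z)-9-angeloyloxy-3,10-dihydroxygermacra-4,11(13)-dien-6,12-olide | C=C1C(=O)O[C@@H]2/C=C(/C)[C@@H](O)CC[C@](C)(O)[C@@H](OC(=O)/C(C)=C\C)C[C@@H]12 | target

## Step count and least certain steps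

Total: 20 steps. Longest linear sequence: 20 steps from 1 (11, 15 and 18 are bought).

**Step 16 (key step).** A ten-membered ring closes slowly, so oligomerization by intermolecular addition and protodeiodination of the alkenylchromium species before it reaches the aldehyde may take over. The fallback moves the ring closure to the C4=C5 olefin by ring-closing metathesis. It sets out from 13. Hydroboration–oxidation of the allyl group would give the primary alcohol F1, Dess–Martin oxidation the aldehyde F2, and isopropenylmagnesium bromide at −78 °C the allylic alcohols F3 (both C3 epimers, ester untouched). Reduction with i-Bu2AlH would give the C5 aldehyde F4 and Wittig methylenation the diene F5. Ring-closing metathesis of F5 with the second-generation Hoveyda–Grubbs catalyst at high dilution should give the cyclodecenol F6, the Z olefin being the less strained isomer of this ring. Dess–Martin oxidation would give the enone F7, DDQ the C9 alcohol F8, and Yamaguchi esterification of F8 with 18 rejoins the route at 24.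

**Step 6.** The Lewis-acid-activated epoxy ketone may rearrange by 1,2-acyl shift, or be opened at C10 rather than C9. The fallback sets out from 8: hydrolysis with dilute HClO4 in aqueous THF (a small nucleophile and a Brønsted acid) should give the trans-diol F9, and selective etherification of its secondary C9 hydroxyl with 2-naphthylmethyl trichloroacetimidate (cat. TfOH) rejoins the route at 9.

**Step 13.** Acylation of the hindered C9 hydroxyl may be slow, and the Z acyl group may isomerize to the E (tiglate) isomer on prolonged heating. The fallback builds the Z olefin after the acylation. It sets out from 17: esterification with 2-[bis(2,2,2-trifluoroethoxy)phosphoryl]propanoic acid (DCC, DMAP) would give the phosphonate ester F10, and Still–Gennari olefination of F10 with acetaldehyde (KN(SiMe3)2, 18-crown-6, THF, −78 °C) rejoins the route at 19.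

**Step 20.** Chemoselectivity may be lost, that is, the secondary allylic alcohols at C3 or C6 may be oxidized beside the primary one. The fallback removes the C3 carbinol from the oxidation step. It sets out from 24: HF·pyridine would give the enone triol F11, TEMPO/PhI(OAc)2 the 3-oxo lactone F12, and Corey–Bakshi–Shibata reduction of F12 as in step 18 rejoins the route at 29.

## Further compounds

F1 | step 16 | C3 primary alcohol from 13 | OCCC[C@](C)(O[Si](CC)(CC)CC)[C@@H](OCc1ccc2ccccc2c1)C[C@@H](C(=C)CO[Si](C)(C)C(C)(C)C)[C@H](O[Si](C)(C)C(C)(C)C)C(=O)OC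
F2 | step 16 | C3 aldehyde ester | O=CCC[C@](C)(O[Si](CC)(CC)CC)[C@@H](OCc1ccc2ccccc2c1)C[C@@H](C(=C)CO[Si](C)(C)C(C)(C)C)[C@H](O[Si](C)(C)C(C)(C)C)C(=O)OC
F3 | step 16 | C3 isopropenyl carbinols (both epimers) | C=C(C)C(O)CC[C@](C)(O[Si](CC)(CC)CC)[C@@H](OCc1ccc2ccccc2c1)C[C@@H](C(=C)CO[Si](C)(C)C(C)(C)C)[C@H](O[Si](C)(C)C(C)(C)C)C(=O)OC
F4 | step 16 | C5 aldehyde | C=C(C)C(O)CC[C@](C)(O[Si](CC)(CC)CC)[C@@H](OCc1ccc2ccccc2c1)C[C@@H](C(=C)CO[Si](C)(C)C(C)(C)C)[C@H](O[Si](C)(C)C(C)(C)C)C=O
F5 | step 16 | metathesis diene | C=C(C)C(O)CC[C@](C)(O[Si](CC)(CC)CC)[C@@H](OCc1ccc2ccccc2c1)C[C@@H](C(=C)CO[Si](C)(C)C(C)(C)C)[C@H](O[Si](C)(C)C(C)(C)C)C=C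
F6 | step 16 | (4Z)-cyclodecenol with C9 2-naphthylmethyl ether | OC1CC[C@](C)(O[Si](CC)(CC)CC)[C@@H](OCc2ccc3ccccc3c2)C[C@@H](C(=C)CO[Si](C)(C)C(C)(C)C)[C@H](O[Si](C)(C)C(C)(C)C)/C=C1/C
F7 | step 16 | (4Z)-cyclodecenone with C9 2-naphthylmethyl ether | O=C1CC[C@](C)(O[Si](CC)(CC)CC)[C@@H](OCc2ccc3ccccc3c2)C[C@@H](C(=C)CO[Si](C)(C)C(C)(C)C)[C@H](O[Si](C)(C)C(C)(C)C)/C=C1/C
F8 | step 16 | (4Z)-cyclodecenone with free C9 hydroxyl | O=C1CC[C@](C)(O[Si](CC)(CC)CC)[C@@H](O)C[C@@H](C(=C)CO[Si](C)(C)C(C)(C)C)[C@H](O[Si](C)(C)C(C)(C)C)/C=C1/C
F9 | step 6 | trans-9,10-diol of the cyclohexanone | C[C@@]1(O)[C@@H](O)C[C@@H](C(=C)CO[Si](C)(C)C(C)(C)C)[C@H](O[Si](C)(C)C(C)(C)C)C1=O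
F10 | step 13 | C9 2-[bis(2,2,2-trifluoroethoxy)phosphoryl]propanoate | C=CC[C@](C)(O[Si](CC)(CC)CC)[C@@H](OC(=O)C(C)P(=O)(OCC(F)(F)F)OCC(F)(F)F)C[C@@H](C(=C)CO[Si](C)(C)C(C)(C)C)[C@H](O[Si](C)(C)C(C)(C)C)/C=C(\I)C
F11 | step 20 | enone triol | O=C1CC[C@](C)(O)[C@@H](OC(=O)/C(C)=C\C)C[C@@H](C(=C)CO)[C@H](O)/C=C1/C
F12 | step 20 | 3-oxo lactone | C=C1C(=O)O[C@@H]2/C=C(/C)C(=O)CC[C@](C)(O)[C@@H](OC(=O)/C(C)=C\C)C[C@@H]12
A1 | alternative 1 | (Z)-enal with 2-(bromomethyl)acrylate terminus | O=C/C=C(/C)[C@@H](O[Si](C)(C)C(C)(C)C)CC[C@](C)(O)[C@@H](OC(=O)/C(C)=C\C)C/C=C(\CBr)C(=O)OC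
A2 | alternative 1 | 3-O-tert-butyldimethylsilyl ether of 29 | C=C1C(=O)O[C@@H]2/C=C(/C)[C@@H](O[Si](C)(C)C(C)(C)C)CC[C@](C)(O)[C@@H](OC(=O)/C(C)=C\C)C[C@@H]12
A3 | alternative 2 | cis-1-vinyl-2-isopropenylcyclohexanol | C=C[C@]1(O)[C@H](C(C)=C)[C@@H](O[Si](C)(C)C(C)(C)C)[C@H](C(=C)CO[Si](C)(C)C(C)(C)C)C[C@@H]1O[Si](C)(C)C(C)(C)C
A4 | alternative 2 | (Z)-cyclodec-5-enone | O=C1CCC/C(C)=C\[C@@H](O[Si](C)(C)C(C)(C)C)[C@H](C(=C)CO[Si](C)(C)C(C)(C)C)C[C@@H]1O[Si](C)(C)C(C)(C)C
A5 | alternative 3 | thirteen-membered bis-allylic ether | C1/C=C(/C)[C@@H](O[Si](C)(C)C(C)(C)C)CC[C@](C)(O[Si](CC)(CC)CC)[C@@H](OCc2ccc3ccccc3c2)C/C=C(/CO[Si](C)(C)C(C)(C)C)CO1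
A6 | alternative 3 | ring-contracted cyclodecenol | O[C@@H]1/C=C(/C)[C@@H](O[Si](C)(C)C(C)(C)C)CC[C@](C)(O[Si](CC)(CC)CC)[C@@H](OCc2ccc3ccccc3c2)C[C@H]1C(=C)CO[Si](C)(C)C(C)(C)C
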